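**Plan**

- Ring B is the phenol ring: C1' carries the bridging oxygen, C2' the hydroxyl, C3' hydrogen, C4'–C6' bromine. Ring A is the 3,5-dibromo-2-methoxyphenoxy ring.
- Retrosynthesis: the C5'–Br bond is cut first (para-bromination of the phenol). C2'–OH is then masked as its acetate and C6'–Br traced back to C6'–SiMe3. Ring B is finally opened at C1'–C2' and C5'–C6', with CO2 put back between C2' and C5'. This gives a 3-acetoxy-5-bromo-2-pyrone and the C-silylated ynol ether of the ring A phenol.
- Enabling feature: C1' of ring B lies between an oxygen-bearing carbon (C2') and a bromine-bearing carbon (C6'), with Br at C4' and H at C3'. Pyrone C3 (O), C4 (H), C5 (Br) and the O- and Si-bearing alkyne carbons deliver exactly this pattern, so the crowded C1'–O bond is never made by substitution on an arene.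
- Forward: the ring A phenol comes from 3,5-dibromosalicylaldehyde (O-methylation, Baeyer–Villiger). It is converted into the ynol ether without organolithium reagents, so the aryl bromides survive (vinylation, bromination with two dehydrobrominations, silylation). The pyrone comes from 3-hydroxy-2-pyrone. Ring B is the only ring formed and arises in the cycloaddition; three functional-group steps finish the route.
- Stereochemistry: the target is achiral and has no stereocenter or stereogenic double bond. The transient sp3 centres and the bromovinyl ether geometry are erased along the way.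

Key step: step 9

Assumption: DBU-induced loss of HBr from the 1,2-dibromoethyl ether is taken to give mainly the (Z)-2-bromovinyl ether; any (E) isomer is carried along, since both isomers give the same alkyne.

**Route**

Step 1
Reactants: 1 3,5-dibromo-2-hydroxybenzaldehyde (3,5-dibromosalicylaldehyde)
Product: 2 3,5-dibromo-2-methoxybenzaldehyde
Conditions: MeI, K2CO3, DMF, rt
Reagents that add atoms: iodomethane, CI
Why: Williamson O-methylation of the acidic phenol should be clean because the phenoxide is the only nucleophile present.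

Step 2
Reactants: 2 3,5-dibromo-2-methoxybenzaldehyde
Product: 4 3,5-dibromo-2-methoxyphenol, via aryl formate 3 (not isolated)
Conditions: mCPBA, CH2Cl2, 40 °C; then K2CO3, MeOH, rt
Reagents that add atoms: mCPBA (3-chloroperoxybenzoic acid), OOC(=O)c1cccc(Cl)c1
Why: Baeyer–Villiger oxidation in which the ortho-methoxy group should let aryl migration outrun hydride migration, followed by methanolysis of the labile aryl formate.

Step 3
Reactants: 4 3,5-dibromo-2-methoxyphenol
Product: 5 1,5-dibromo-3-(ethenyloxy)-2-methoxybenzene
Conditions: vinyl acetate, [IrCl(cod)]2 (1 mol %), Na2CO3, toluene, 100 °C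
Reagents that add atoms: vinyl acetate, C=COC(C)=O
Why: Iridium-catalysed transfer vinylation (addition of the iridium phenoxide across vinyl acetate, then β-acetate elimination) is mild enough to leave the C–Br bonds untouched.

Step 4
Reactants: 5 1,5-dibromo-3-(ethenyloxy)-2-methoxybenzene
Product: 7 1,5-dibromo-3-{[(Z)-2-bromoethenyl]oxy}-2-methoxybenzene, via 1,2-dibromoethyl ether 6 (not isolated)
Conditions: Br2, CH2Cl2, −78 °C; then DBU, −78 °C → rt
Reagents that add atoms: bromine, BrBr
Why: Electrophilic addition of bromine to the enol ether double bond is far faster than bromination of the deactivated ring, and DBU then removes HBr from the α-bromo ether (elimination through the oxocarbenium-like C–Br bond), as in the bromination–elimination route to 2-bromo enol ethers.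

Step 5
Reactants: 7 1,5-dibromo-3-{[(Z)-2-bromoethenyl]oxy}-2-methoxybenzene
Product: 8 1,5-dibromo-3-(ethynyloxy)-2-methoxybenzene
Conditions: KOt-Bu, THF, −78 → 0 °C
Reagents that add atoms: none
Why: Anti-periplanar E2 dehydrobromination of the (Z)-bromovinyl ether by the alkoxide gives the terminal ynol ether; an alkoxide is chosen because an alkyllithium would exchange the aryl bromides.

Step 6
Reactants: 8 1,5-dibromo-3-(ethynyloxy)-2-methoxybenzene
Product: 9 [(3,5-dibromo-2-methoxyphenoxy)ethynyl]trimethylsilane
Conditions: LiN(SiMe3)2, THF, −78 °C; then Me3SiCl, −78 °C → rt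
Reagents that add atoms: chlorotrimethylsilane, C[Si](C)(C)Cl
Why: Deprotonation of the terminal alkyne by a non-nucleophilic amide, which can neither exchange bromine for lithium nor metalate the ring, followed by C-silylation of the lithium acetylide.

Step 7
Reactants: 10 3-hydroxy-2H-pyran-2-one
Product: 11 2-oxo-2H-pyran-3-yl acetate
Conditions: Ac2O, pyridine, CH2Cl2, 0 °C → rt
Reagents that add atoms: acetic anhydride, CC(=O)OC(C)=O
Why: Pyridine-mediated O-acylation of the acidic enolic hydroxyl.

Step 8
Reactants: 11 2-oxo-2H-pyran-3-yl acetate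
Product: 13 5-bromo-2-oxo-2H-pyran-3-yl acetate, via 5,6-dibromide 12 (not isolated)
Conditions: Br2, CH2Cl2, 0 °C → rt; then Et3N, 0 °C
Reagents that add atoms: bromine, BrBr
Why: With C3 blocked and its oxygen lone pair tied up in the ester, the C5=C6 enol-lactone double bond should be the most electron-rich site, so bromine adds there (electrophilic addition) and Et3N removes the vinylogously acidic C5–H with loss of the C6 bromide (addition–elimination bromination), leaving bromine at C5.

Step 9
Reactants: 9 [(3,5-dibromo-2-methoxyphenoxy)ethynyl]trimethylsilane; 13 5-bromo-2-oxo-2H-pyran-3-yl acetate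
Product: 15 5-bromo-2-(3,5-dibromo-2-methoxyphenoxy)-3-(trimethylsilyl)phenyl acetate, via bridged lactone 14 (not isolated)
Conditions: 13 (1.5 equiv), xylene, 140 °C, sealed tube
Reagents that add atoms: none
Why: The 2-pyrone 13, made electron-poor by the lactone carbonyl, the C5 bromine and the inductively withdrawing C3 acetoxy group, acts as the 4π component in an inverse-electron-demand Diels–Alder reaction with the electron-rich alkyne of 9, and the bridged lactone 14 then expels CO2 by a retro-[4+2] step. The closest known reaction type is the thermal cycloaddition–decarboxylation of bromo-2-pyrones with electron-rich alkynes and enol ethers to give substituted benzenes. Ring B closes in one concerted six-membered [4+2] event across pyrone C3/C6 and the two alkyne carbons (forming C1'–C2' and C5'–C6') and becomes aromatic when the CO2 bridge leaves. No stereocenter results, since both bridgeheads of 14 end as sp2 carbons. The step needs regioselectivity: the silicon-bearing alkyne carbon has the larger HOMO coefficient, because charge developing at its neighbour is stabilised by the oxygen lone pair and the β-silicon effect; it should therefore bond to pyrone C6, the terminus with the larger LUMO coefficient, so that the aryloxy carbon bonds to C3 next to the acetoxy group. The aryl ynol ether has no β-hydrogen for a retro-ene fragmentation and should tolerate the temperature required.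

Step 10
Reactants: 15 5-bromo-2-(3,5-dibromo-2-methoxyphenoxy)-3-(trimethylsilyl)phenyl acetate
Product: 16 3,5-dibromo-2-(3,5-dibromo-2-methoxyphenoxy)phenyl acetate
Conditions: Br2, CH2Cl2, 0 °C → rt
Reagents that add atoms: bromine, BrBr
Why: Electrophilic ipso-substitution (bromodesilylation): attack at the silicon-bearing carbon gives a β-silyl-stabilised arenium ion that loses Me3SiBr, which should be much faster than C–H bromination of either deactivated ring.

Step 11
Reactants: 16 3,5-dibromo-2-(3,5-dibromo-2-methoxyphenoxy)phenyl acetate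
Product: 17 3,5-dibromo-2-(3,5-dibromo-2-methoxyphenoxy)phenol
Conditions: K2CO3, MeOH, rt
Reagents that add atoms: none
Why: Base-mediated methanolysis (transesterification) of the aryl acetate; the aryl ethers and C–Br bonds are inert to carbonate in methanol.

Step 12
Reactants: 17 3,5-dibromo-2-(3,5-dibromo-2-methoxyphenoxy)phenol
Product: 18 3,4,5-tribromo-2-(3,5-dibromo-2-methoxyphenoxy)phenol
Conditions: NBS (1.0 equiv), MeCN, 0 °C → rt
Reagents that add atoms: N-bromosuccinimide, O=C1CCC(=O)N1Br
Why: Electrophilic aromatic bromination directed by the free hydroxyl: ring B is the only strongly activated ring and NBS in acetonitrile is a para-selective system for phenols, so bromine should enter C5' (para) in preference to C3' (ortho), with one equivalent at low temperature limiting a second bromination.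

**Compound list**

1 | 3,5-dibromo-2-hydroxybenzaldehyde (3,5-dibromosalicylaldehyde) | O=Cc1cc(Br)cc(Br)c1O | starting material
2 | 3,5-dibromo-2-methoxybenzaldehyde | COc1c(Br)cc(Br)cc1C=O | intermediate
3 | 3,5-dibromo-2-methoxyphenyl formate (not isolated) | COc1c(Br)cc(Br)cc1OC=O | intermediate
4 | 3,5-dibromo-2-methoxyphenol | COc1c(Br)cc(Br)cc1O | intermediate
5 | 1,5-dibromo-3-(ethenyloxy)-2-methoxybenzene | COc1c(Br)cc(Br)cc1OC=C | intermediate
6 | 1,5-dibromo-3-(1,2-dibromoethoxy)-2-methoxybenzene (racemic, not isolated) | COc1c(Br)cc(Br)cc1OC(Br)CBr | intermediate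
7 | 1,5-dibromo-3-{[(Z)-2-bromoethenyl]oxy}-2-methoxybenzene | COc1c(Br)cc(Br)cc1O/C=C\Br | intermediate
8 | 1,5-dibromo-3-(ethynyloxy)-2-methoxybenzene | COc1c(Br)cc(Br)cc1OC#C | intermediate
9 | [(3,5-dibromo-2-methoxyphenoxy)ethynyl]trimethylsilane | COc1c(Br)cc(Br)cc1OC#C[Si](C)(C)C | intermediate
10 | 3-hydroxy-2H-pyran-2-one | OC1=CC=COC1=O | starting material
11 | 2-oxo-2H-pyran-3-yl acetate | CC(=O)OC1=CC=COC1=O | intermediate
12 | trans-5,6-dibromo-2-oxo-5,6-dihydro-2H-pyran-3-yl acetate (racemic, one enantiomer drawn, not isolated) | CC(=O)OC1=C[C@H](Br)[C@@H](Br)OC1=O | intermediate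
13 | 5-bromo-2-oxo-2H-pyran-3-yl acetate | CC(=O)OC1=CC(Br)=COC1=O | intermediate
14 | 7-bromo-5-(3,5-dibromo-2-methoxyphenoxy)-3-oxo-6-(trimethylsilyl)-2-oxabicyclo[2.2.2]octa-5,7-dien-4-yl acetate (racemic; the bicycle allows only one relative configuration of the two bridgeheads; not isolated) | CC(=O)OC12C=C(Br)C(OC1=O)C([Si](C)(C)C)=C2Oc3cc(Br)cc(Br)c3OC | intermediate
15 | 5-bromo-2-(3,5-dibromo-2-methoxyphenoxy)-3-(trimethylsilyl)phenyl acetate | COc1c(Br)cc(Br)cc1Oc1c(OC(C)=O)cc(Br)cc1[Si](C)(C)C | intermediate
16 | 3,5-dibromo-2-(3,5-dibromo-2-methoxyphenoxy)phenyl acetate | COc1c(Br)cc(Br)cc1Oc1c(OC(C)=O)cc(Br)cc1Br | intermediate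
17 | 3,5-dibromo-2-(3,5-dibromo-2-methoxyphenoxy)phenol | COc1c(Br)cc(Br)cc1Oc1c(O)cc(Br)cc1Br | intermediate
18 | 3,4,5-tribromo-2-(3,5-dibromo-2-methoxyphenoxy)phenol | COc1c(Br)cc(Br)cc1Oc1c(O)cc(Br)c(Br)c1Br | target

**Step count and risks**

Total steps: 12. Longest linear sequence: 10 (steps 1–6 and 9–12); the pyrone branch (steps 7–8) joins at step 9.

Step 12 is the most likely to fail. The electrophile may attack the ortho carbon C3', which is less crowded than the para carbon C5' wedged between two bromines, or a second bromination may follow. The fallback sets out from 17 and returns at 18; it turns the hydroxyl into a bulky ether so that C3' is shielded. Compound 17 would be silylated with i-Pr3SiOTf and 2,6-lutidine in CH2Cl2 to [3,5-dibromo-2-(3,5-dibromo-2-methoxyphenoxy)phenoxy]tri(propan-2-yl)silane F1, whose silyl group is pushed toward C3' by the neighbouring aryloxy substituent. NBS in DMF should then brominate only para to the silyloxy group, giving [3,4,5-tribromo-2-(3,5-dibromo-2-methoxyphenoxy)phenoxy]tri(propan-2-yl)silane F2, and Bu4NF in THF would release 18.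

Step 9 is the second risk. The cycloaddition may be too slow below the temperature at which the pyrone or the ynol ether degrades, or the hindered silyl terminus may erode regiocontrol. The fallback sets out from 8 and returns at 16; it replaces silicon by tin. Compound 8 would be deprotonated with LiN(SiMe3)2 in THF at −78 °C and quenched with Bu3SnCl to give tributyl[(3,5-dibromo-2-methoxyphenoxy)ethynyl]stannane F3. The C–Sn bond is a stronger σ-donor and is longer, so the alkyne should be more nucleophilic, more strongly polarised and less congested at the reacting carbon. Heating F3 with 13 in toluene should give, through the bridged lactone 7-bromo-5-(3,5-dibromo-2-methoxyphenoxy)-3-oxo-6-(tributylstannyl)-2-oxabicyclo[2.2.2]octa-5,7-dien-4-yl acetate F4 and loss of CO2, 5-bromo-2-(3,5-dibromo-2-methoxyphenoxy)-3-(tributylstannyl)phenyl acetate F5. Bromodestannylation of F5 with Br2 in CH2Cl2 at −78 °C would lead directly to 16.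

Step 8 is the third risk. Bromine may be steered by the acyloxy oxygen to C4 or C6 instead of C5, or the dibromide may lose HBr in the wrong sense. The fallback sets out from 10 and returns at 17; it carries the C3 oxygen as a sulfonate, which is a much weaker π-donor than the acetate and also makes the diene more electron-poor. Compound 10 with MsCl and Et3N in CH2Cl2 would give 2-oxo-2H-pyran-3-yl methanesulfonate F6. Br2 and then Et3N should convert it, by way of trans-5,6-dibromo-2-oxo-5,6-dihydro-2H-pyran-3-yl methanesulfonate F7, into 5-bromo-2-oxo-2H-pyran-3-yl methanesulfonate F8. Heating F8 with 9 in xylene should pass through the bridged lactone 7-bromo-5-(3,5-dibromo-2-methoxyphenoxy)-3-oxo-6-(trimethylsilyl)-2-oxabicyclo[2.2.2]octa-5,7-dien-4-yl methanesulfonate F9 to 5-bromo-2-(3,5-dibromo-2-methoxyphenoxy)-3-(trimethylsilyl)phenyl methanesulfonate F10. Br2 in CH2Cl2 would give 3,5-dibromo-2-(3,5-dibromo-2-methoxyphenoxy)phenyl methanesulfonate F11, and KOH in MeOH/THF at 60 °C would cleave the sulfonate to 17.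

**Further compounds**

F1 | step 12 | [3,5-dibromo-2-(3,5-dibromo-2-methoxyphenoxy)phenoxy]tri(propan-2-yl)silane | COc1c(Br)cc(Br)cc1Oc1c(O[Si](C(C)C)(C(C)C)C(C)C)cc(Br)cc1Br
F2 | step 12 | [3,4,5-tribromo-2-(3,5-dibromo-2-methoxyphenoxy)phenoxy]tri(propan-2-yl)silane | COc1c(Br)cc(Br)cc1Oc1c(O[Si](C(C)C)(C(C)C)C(C)C)cc(Br)c(Br)c1Br
F3 | step 9 | tributyl[(3,5-dibromo-2-methoxyphenoxy)ethynyl]stannane | COc1c(Br)cc(Br)cc1OC#C[Sn](CCCC)(CCCC)CCCC
F4 | step 9 | 7-bromo-5-(3,5-dibromo-2-methoxyphenoxy)-3-oxo-6-(tributylstannyl)-2-oxabicyclo[2.2.2]octa-5,7-dien-4-yl acetate (racemic) | CC(=O)OC12C=C(Br)C(OC1=O)C([Sn](CCCC)(CCCC)CCCC)=C2Oc3cc(Br)cc(Br)c3OC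
F5 | step 9 | 5-bromo-2-(3,5-dibromo-2-methoxyphenoxy)-3-(tributylstannyl)phenyl acetate | COc1c(Br)cc(Br)cc1Oc1c(OC(C)=O)cc(Br)cc1[Sn](CCCC)(CCCC)CCCC
F6 | step 8 | 2-oxo-2H-pyran-3-yl methanesulfonate | CS(=O)(=O)OC1=CC=COC1=O
F7 | step 8 | trans-5,6-dibromo-2-oxo-5,6-dihydro-2H-pyran-3-yl methanesulfonate (racemic, one enantiomer drawn) | CS(=O)(=O)OC1=C[C@H](Br)[C@@H](Br)OC1=O
F8 | step 8 | 5-bromo-2-oxo-2H-pyran-3-yl methanesulfonate | CS(=O)(=O)OC1=CC(Br)=COC1=O
F9 | step 8 | 7-bromo-5-(3,5-dibromo-2-methoxyphenoxy)-3-oxo-6-(trimethylsilyl)-2-oxabicyclo[2.2.2]octa-5,7-dien-4-yl methanesulfonate (racemic) | CS(=O)(=O)OC12C=C(Br)C(OC1=O)C([Si](C)(C)C)=C2Oc3cc(Br)cc(Br)c3OC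
F10 | step 8 | 5-bromo-2-(3,5-dibromo-2-methoxyphenoxy)-3-(trimethylsilyl)phenyl methanesulfonate | COc1c(Br)cc(Br)cc1Oc1c(OS(C)(=O)=O)cc(Br)cc1[Si](C)(C)C
F11 | step 8 | 3,5-dibromo-2-(3,5-dibromo-2-methoxyphenoxy)phenyl methanesulfonate | COc1c(Br)cc(Br)cc1Oc1c(OS(C)(=O)=O)cc(Br)cc1Br
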